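## Retrosynthetic overview

1. Feature: in ring C the neighbouring carbons C3 (enol OH) and C4 (C=O) are both oxidised. The 3-hydroxy-4-pyranone is the enol of a 2-arylchroman-3,4-dione, one oxidation level above an acyloin, so C3–C4 can be cut back to two aldehyde carbons.
2. Target <= hydrogenolysis of five benzyl ethers <= oxidation of the C3/C4 ketol <= carbene-catalysed intramolecular crossed benzoin of a dialdehyde (ring A CHO = C4; ArO–CH(Ar)–CHO = C2/C3). Ring C is the only ring built, and it is built last.
3. Dialdehyde <= O1–C2 ether bond (hindered salicylaldehyde + methyl bromo(4-methoxyphenyl)acetate), then one exhaustive reduction and one exhaustive oxidation instead of carbonyl masking.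
4. Salicylaldehyde <= chelation-directed ortho-formylation <= C8–CH2 bond by Friedel–Crafts benzylation of 3,5-bis(benzyloxy)phenol with the ring A' benzylic alcohol, a union that tolerates the ketone.
5. Ring A' alcohol <= 2,4,6-trihydroxytoluene by C-acylation with 3-(4-hydroxyphenyl)propanoic acid, para-O-methylation, formylation, benzylation and aldehyde reduction.

Key step: step 12

Remark on the chemistry: the target has no stereocentre. Every intermediate with an sp3 C2 is racemic, and one enantiomer is drawn only for bookkeeping.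
Abbreviation: Ar' = 2,4-bis(benzyloxy)-3-{3-[4-(benzyloxy)phenyl]propanoyl}-6-methoxy-5-methylphenyl (protected ring A' with its acyl chain).

## Route

Step 1
Reactants: 1 2,4,6-trihydroxytoluene; 2 3-(4-hydroxyphenyl)propanoic acid
Product: 3 3-(4-hydroxyphenyl)-1-(2,4,6-trihydroxy-3-methylphenyl)propan-1-one
Conditions: BF3·OEt2 (solvent), 85 °C; aq. NaOAc work-up
Reagents that add atoms: none
Why: Friedel–Crafts C-acylation of a phloroglucinol by the BF3-activated acid should occur once, at either of the two equivalent free carbons of 1, because the chelated aryl ketone formed is deactivated and the monohydric ring of 2 is far less nucleophilic.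

Step 2
Reactants: 3 3-(4-hydroxyphenyl)-1-(2,4,6-trihydroxy-3-methylphenyl)propan-1-one
Product: 4 1-(2,6-dihydroxy-4-methoxy-3-methylphenyl)-3-(4-hydroxyphenyl)propan-1-one
Conditions: Me2SO4 (1.0 equiv), K2CO3 (1.0 equiv), acetone, reflux
Reagents that add atoms: dimethyl sulfate COS(=O)(=O)OC
Why: Williamson methylation with one equivalent of weak base should select the hydroxyl para to the ketone, which is the most acidic and is not hydrogen-bonded to the carbonyl, while the markedly less acidic ring B' phenol stays protonated.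

Step 3
Reactants: 4 1-(2,6-dihydroxy-4-methoxy-3-methylphenyl)-3-(4-hydroxyphenyl)propan-1-one
Product: 5 2,4-dihydroxy-3-[3-(4-hydroxyphenyl)propanoyl]-6-methoxy-5-methylbenzaldehyde
Conditions: Cl2CHOMe (1.1 equiv), TiCl4 (3.5 equiv), CH2Cl2, −20 to 0 °C; then ice-cold 1 M HCl
Reagents that add atoms: dichloromethyl methyl ether COC(Cl)Cl; water O
Why: Rieche formylation should strike the single unsubstituted carbon of the trioxygenated ring A', which lies ortho to a titanium phenoxide and is much more nucleophilic than ring B', and unlike a Vilsmeier reagent this electrophile does not condense at the ketone α-methylene to close a chromone.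

Step 4
Reactants: 5 2,4-dihydroxy-3-[3-(4-hydroxyphenyl)propanoyl]-6-methoxy-5-methylbenzaldehyde
Product: 6 2,4-bis(benzyloxy)-3-{3-[4-(benzyloxy)phenyl]propanoyl}-6-methoxy-5-methylbenzaldehyde (Ar'CHO)
Conditions: BnBr (4 equiv), K2CO3 (5 equiv), n-Bu4NI (cat.), DMF, 60 °C
Reagents that add atoms: benzyl bromide BrCc1ccccc1
Why: Williamson benzylation in a dipolar aprotic solvent with heating should overcome the hydrogen bonding of the two ring A' hydroxyls and cap the ring B' phenol, and rearomatising C-benzylation is excluded because ring A' has no free carbon left.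

Step 5
Reactants: 6 Ar'CHO
Product: 7 1-[2,6-bis(benzyloxy)-3-(hydroxymethyl)-4-methoxy-5-methylphenyl]-3-[4-(benzyloxy)phenyl]propan-1-one (Ar'CH2OH)
Conditions: NaBH4 (0.5 equiv), THF–MeOH, −20 °C
Reagents that add atoms: none
Why: Borohydride reduction should be chemoselective for the aldehyde because the ketone is flanked by two ortho benzyloxy groups and is attacked far more slowly at low temperature.

Step 6
Reactants: 7 Ar'CH2OH; 8 3,5-bis(benzyloxy)phenol
Product: 9 3,5-bis(benzyloxy)-2-(Ar'CH2)phenol
Conditions: 8 (3 equiv), H2SO4 on SiO2 (cat.), CH2Cl2, 0 °C to rt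
Reagents that add atoms: none
Why: In this acid-catalysed Friedel–Crafts benzylation the 2,4,6-trialkoxybenzylic alcohol ionises under very mild acid, its own ring has no free carbon for self-condensation, and the excess phenol should be attacked (reversibly) at C2 next to the small hydroxyl rather than at C4 between two benzyloxy groups, as is known for acid-catalysed allylation of this same phenol.

Step 7
Reactants: 9 3,5-bis(benzyloxy)-2-(Ar'CH2)phenol
Product: 10 4,6-bis(benzyloxy)-2-hydroxy-3-(Ar'CH2)benzaldehyde
Conditions: MgCl2 (anhydrous, 2 equiv), Et3N (4 equiv), (CH2O)n (7 equiv), MeCN, reflux; then 1 M HCl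
Reagents that add atoms: paraformaldehyde (as formaldehyde) C=O
Why: Magnesium-mediated ortho-formylation (Casnati–Skattebøl) delivers formaldehyde inside the magnesium phenoxide chelate and so reaches only the one free carbon ortho to the hydroxyl, leaving the carbon between the two benzyloxy groups untouched.

Step 8
Reactants: 11 methyl 2-(4-methoxyphenyl)acetate
Product: 12 methyl 2-bromo-2-(4-methoxyphenyl)acetate (racemic)
Conditions: NBS (1.05 equiv), 2,2'-azobis(2-methylpropionitrile) (5 mol %), PhCF3, reflux
Reagents that add atoms: N-bromosuccinimide O=C1CCC(=O)N1Br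
Why: Wohl–Ziegler bromination abstracts the doubly activated (benzylic and α-ester) hydrogen, and radical conditions in a non-polar solvent suppress ionic bromination of the anisole ring.

Step 9
Reactants: 10 4,6-bis(benzyloxy)-2-hydroxy-3-(Ar'CH2)benzaldehyde; 12 methyl 2-bromo-2-(4-methoxyphenyl)acetate
Product: 13 methyl 2-[3,5-bis(benzyloxy)-2-formyl-6-(Ar'CH2)phenoxy]-2-(4-methoxyphenyl)acetate (racemic)
Conditions: 12 (1.5 equiv), Cs2CO3 (1.5 equiv), DMF, rt to 40 °C
Reagents that add atoms: none
Why: In this Williamson O-alkylation the caesium phenoxide displaces the very reactive 4-methoxybenzylic α-bromo ester to form O1–C2, and the mild temperature keeps the ester enolate from adding to the hindered, electron-rich aldehyde.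

Step 10
Reactants: 13 methyl 2-[3,5-bis(benzyloxy)-2-formyl-6-(Ar'CH2)phenoxy]-2-(4-methoxyphenyl)acetate
Product: 14 triol: 2-aryloxy-2-(4-methoxyphenyl)ethanol whose ring A carries CH2OH in place of CHO and whose ring A' ketone is reduced to the carbinol (mixture of carbinol epimers)
Conditions: LiAlH4 (3 equiv), THF, 0 °C to rt; H2O/aq. NaOH work-up
Reagents that add atoms: none
Why: Exhaustive hydride reduction takes ester, aldehyde and ketone together to the triol, which removes the need to mask one carbonyl while another is adjusted, and the unselective new carbinol centre is erased in step 11.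

Step 11
Reactants: 14 triol
Product: 15 2-[3,5-bis(benzyloxy)-2-formyl-6-(Ar'CH2)phenoxy]-2-(4-methoxyphenyl)acetaldehyde (racemic dialdehyde)
Conditions: Dess–Martin periodinane (4.5 equiv), NaHCO3 (excess), CH2Cl2, 0 °C to rt; short pad of deactivated silica, used at once
Reagents that add atoms: none
Why: Dess–Martin oxidation under bicarbonate buffer converts both primary alcohols to aldehydes and the secondary benzylic alcohol back to the ketone without over-oxidation, and its near-neutral, non-aqueous medium spares the enolisable α-aryloxy aldehyde and the acid-labile trialkoxybenzylic alcohol.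

Step 12
Reactants: 15 racemic dialdehyde
Product: 17 5,7-bis(benzyloxy)-3-hydroxy-2-(4-methoxyphenyl)-8-(Ar'CH2)chroman-4-one (racemic 2,3-trans ketol), via Breslow enaminol 16 (not isolated)
Conditions: 2-(pentafluorophenyl)-6,7-dihydro-5H-pyrrolo[2,1-c][1,2,4]triazol-2-ium tetrafluoroborate (20 mol %), i-Pr2NEt (20 mol %), degassed toluene (0.01 M), 40 °C, Ar
Reagents that add atoms: none
Why: The free triazolylidene adds reversibly to the ring A aldehyde, where two ortho alkoxy groups favour the adduct, and proton transfer gives Breslow enaminol 16, an acyl-anion equivalent at C4. C4 then attacks the α-aryloxy aldehyde carbon C3, made the better electrophile by the inductive pull of O1, in a 6-(enolexo)-exo-trig closure that forms C3–C4 and ring C, and collapse of the adduct releases the carbene and the C4 ketone. The closest known reactions are the carbene-catalysed intramolecular crossed benzoin of 2-(2-oxoalkoxy)benzaldehydes to 3-hydroxychroman-4-ones and the cyclisation of 1,6-dialdehydes to 2-hydroxycyclohexanones. The new C3 carbinol centre should be set trans to C2 by a chair-like transition state that keeps the 4-methoxyphenyl group and the developing alkoxide equatorial; it can equilibrate through the enediol and is erased in step 13. The step needs cyclisation rather than dimerisation (six-atom tether, high dilution); it needs carbene engagement at the aryl rather than the aliphatic aldehyde, since an enaminol at C3 could expel the ring A aryloxide from C2, and the fully branched α-carbon with its bulky aryloxy group shields that carbonyl; and it needs no enolate chemistry at C2, which the acidic N-C6F5 azolium allows by working with a substoichiometric tertiary amine. Any 4-hydroxychroman-3-one formed by the reverse polarity is carried on, because step 13 converges both ketols.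

Step 13
Reactants: 17 racemic ketol
Product: 19 5,7-bis(benzyloxy)-3-hydroxy-2-(4-methoxyphenyl)-8-(Ar'CH2)-4H-chromen-4-one (pentabenzyl flavonol), via chroman-3,4-dione 18 (not isolated)
Conditions: Cu(OAc)2 (20 mol %), air, AcOH–toluene 1:1, 60 °C
Reagents that add atoms: none
Why: Copper-catalysed aerobic oxidation of an acyloin to the 1,2-dione (the benzoin-to-benzil reaction type) runs through a copper enediolate, so all ketol isomers converge on dione 18, which enolises at once by loss of the C2 hydrogen to the aromatic 3-hydroxy-4-pyranone, while acetic acid keeps the flavonol protonated and guards it against copper-mediated oxygenolysis.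

Step 14
Reactants: 19 pentabenzyl flavonol
Product: 20 4'''-hydroxytrianguletin
Conditions: H2 (1 atm), 10% Pd/C, THF–MeOH, rt
Reagents that add atoms: none
Why: Catalytic hydrogenolysis cleaves the five O-benzyl bonds under conditions that leave the pyranone double bond, the hydrogen-bonded aryl ketone, both methyl ethers and the diarylmethane bridge untouched.

## Compound list

1 | 2,4,6-trihydroxytoluene | Cc1c(O)cc(O)cc1O | starting material
2 | 3-(4-hydroxyphenyl)propanoic acid | O=C(O)CCc1ccc(O)cc1 | starting material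
3 | 3-(4-hydroxyphenyl)-1-(2,4,6-trihydroxy-3-methylphenyl)propan-1-one | Cc1c(O)cc(O)c(C(=O)CCc2ccc(O)cc2)c1O | intermediate
4 | 1-(2,6-dihydroxy-4-methoxy-3-methylphenyl)-3-(4-hydroxyphenyl)propan-1-one | Cc1c(OC)cc(O)c(C(=O)CCc2ccc(O)cc2)c1O | intermediate
5 | 2,4-dihydroxy-3-[3-(4-hydroxyphenyl)propanoyl]-6-methoxy-5-methylbenzaldehyde | Cc1c(OC)c(C=O)c(O)c(C(=O)CCc2ccc(O)cc2)c1O | intermediate
6 | tribenzyl aldehyde Ar'CHO | Cc1c(OC)c(C=O)c(OCc2ccccc2)c(C(=O)CCc2ccc(OCc3ccccc3)cc2)c1OCc1ccccc1 | intermediate
7 | ring A' benzylic alcohol Ar'CH2OH | Cc1c(OC)c(CO)c(OCc2ccccc2)c(C(=O)CCc2ccc(OCc3ccccc3)cc2)c1OCc1ccccc1 | intermediate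
8 | 3,5-bis(benzyloxy)phenol | Oc1cc(OCc2ccccc2)cc(OCc2ccccc2)c1 | starting material
9 | 3,5-bis(benzyloxy)-2-(Ar'CH2)phenol | Oc1cc(OCc2ccccc2)cc(OCc2ccccc2)c1Cc1c(OCc2ccccc2)c(C(=O)CCc2ccc(OCc3ccccc3)cc2)c(OCc2ccccc2)c(C)c1OC | intermediate
10 | 4,6-bis(benzyloxy)-2-hydroxy-3-(Ar'CH2)benzaldehyde | O=Cc1c(O)c(Cc2c(OCc3ccccc3)c(C(=O)CCc3ccc(OCc4ccccc4)cc3)c(OCc3ccccc3)c(C)c2OC)c(OCc2ccccc2)cc1OCc1ccccc1 | intermediate
11 | methyl 2-(4-methoxyphenyl)acetate | COC(=O)Cc1ccc(OC)cc1 | starting material
12 | methyl 2-bromo-2-(4-methoxyphenyl)acetate (racemic, one enantiomer drawn) | COc1ccc([C@@H](C(=O)OC)Br)cc1 | intermediate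
13 | aryloxy ester aldehyde (racemic, one enantiomer drawn) | COc1ccc([C@H](C(=O)OC)Oc2c(Cc3c(OCc4ccccc4)c(C(=O)CCc4ccc(OCc5ccccc5)cc4)c(OCc4ccccc4)c(C)c3OC)c(OCc3ccccc3)cc(OCc3ccccc3)c2C=O)cc1 | intermediate
14 | triol (racemic at C2, one enantiomer drawn; carbinol centre a mixture, not specified) | COc1ccc([C@H](CO)Oc2c(Cc3c(OCc4ccccc4)c(C(O)CCc4ccc(OCc5ccccc5)cc4)c(OCc4ccccc4)c(C)c3OC)c(OCc3ccccc3)cc(OCc3ccccc3)c2CO)cc1 | intermediate
15 | dialdehyde, key-step precursor (racemic, one enantiomer drawn) | COc1ccc([C@H](C=O)Oc2c(Cc3c(OCc4ccccc4)c(C(=O)CCc4ccc(OCc5ccccc5)cc4)c(OCc4ccccc4)c(C)c3OC)c(OCc3ccccc3)cc(OCc3ccccc3)c2C=O)cc1 | intermediate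
16 | Breslow enaminol, carbene adduct at the ring A aldehyde carbon of 15 (alkene geometry not specified) | COc1ccc([C@H](C=O)Oc2c(Cc3c(OCc4ccccc4)c(C(=O)CCc4ccc(OCc5ccccc5)cc4)c(OCc4ccccc4)c(C)c3OC)c(OCc3ccccc3)cc(OCc3ccccc3)c2C(O)=C2N(c3c(F)c(F)c(F)c(F)c3F)N=C3CCCN23)cc1 | intermediate (not isolated)
17 | protected dihydroflavonol, key-step product (racemic, trans isomer drawn; either isomer serves) | COc1ccc(cc1)[C@@H]1[C@H](C(=O)c2c(OCc3ccccc3)cc(OCc3ccccc3)c(Cc3c(OCc4ccccc4)c(C(=O)CCc4ccc(OCc5ccccc5)cc4)c(OCc4ccccc4)c(C)c3OC)c2O1)O | intermediate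
18 | 5,7-bis(benzyloxy)-2-(4-methoxyphenyl)-8-(Ar'CH2)chromane-3,4-dione (racemic, one enantiomer drawn) | COc1ccc(cc1)[C@@H]1C(=O)C(=O)c2c(OCc3ccccc3)cc(OCc3ccccc3)c(Cc3c(OCc4ccccc4)c(C(=O)CCc4ccc(OCc5ccccc5)cc4)c(OCc4ccccc4)c(C)c3OC)c2O1 | intermediate (not isolated)
19 | pentabenzyl flavonol | COc1ccc(-c2oc3c(Cc4c(OCc5ccccc5)c(C(=O)CCc5ccc(OCc6ccccc6)cc5)c(OCc5ccccc5)c(C)c4OC)c(OCc4ccccc4)cc(OCc4ccccc4)c3c(=O)c2O)cc1 | intermediate
20 | 4'''-hydroxytrianguletin | COc1ccc(-c2oc3c(Cc4c(O)c(C(=O)CCc5ccc(O)cc5)c(O)c(C)c4OC)c(O)cc(O)c3c(=O)c2O)cc1 | target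

## Step count and risks

Total step count: 14. Longest linear sequence: 13 steps (steps 1–7 and 9–14, from 2,4,6-trihydroxytoluene).

**Step 12 (key step).**
- What may go wrong: the carbene may add at the aliphatic aldehyde and the ring A aryloxide may then be lost from C2 (internal redox acyl transfer). An aldol-type closure from C2 onto the aryl aldehyde may compete. The doubly ortho-substituted, electron-rich aryl aldehyde may simply not turn over.
- Fallback: ring C is closed at C4–C4a by Friedel–Crafts acylation instead, setting out from phenol 9.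
- Opening of commercial racemic methyl trans-3-(4-methoxyphenyl)oxirane-2-carboxylate (COc1ccc(cc1)[C@H]2[C@@H](O2)C(=O)OC) by the phenoxide at its benzylic carbon, with inversion (Cs2CO3 cat., DMF, 70 °C), should give the β-aryloxy-α-hydroxy ester F1.
- LiOH in THF–H2O gives the hydroxy acid F2.
- Trifluoroacetic anhydride in CH2Cl2 forms the mixed anhydride, caps the hydroxyl and acylates the only free carbon ortho to O1 of the activated ring A. This gives the 3-O-trifluoroacetyl chromanone F3.
- NaHCO3 in MeOH removes the trifluoroacetate, and the route is rejoined at ketol 17.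

**Step 6.**
- What may go wrong: attack may occur para to the hydroxyl, a second benzylation may follow, or acid may cause loss or migration of benzyl groups.
- Fallback: a regiochemically fixed directed metalation and cross-coupling that sets out from 8 and 7.
- Phenol 8 with diethylcarbamoyl chloride (K2CO3, MeCN, reflux) gives the aryl diethylcarbamate F4.
- Alcohol 7 with PBr3 (Et2O, 0 °C) gives the ring A' benzylic bromide F5, used crude.
- Ortho-lithiation of F4 between the carbamate and a benzyloxy group (s-BuLi, TMEDA, THF, −78 °C) and immediate transmetalation with ZnCl2 give the arylzinc chloride F6, which no longer attacks or enolises the ketone.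
- Negishi coupling of F6 with F5 (Pd(PPh3)4, 5 mol %, THF, 0 °C to rt) gives the coupled carbamate F7.
- NaOH in EtOH at reflux cleaves the carbamate, and the route is rejoined at phenol 9.

**Step 9.**
- What may go wrong: alkylation of the hindered, hydrogen-bonded phenoxide may be slow enough for the labile bromide to decay by solvolysis or self-condensation. Base may also induce aldol closure of the product enolate onto the neighbouring aldehyde.
- Fallback: a base-free Mitsunobu etherification that sets out from 10 and uses commercial methyl 2-hydroxy-2-(4-methoxyphenyl)acetate (COC(=O)C(O)c1ccc(OC)cc1), PPh3 and DIAD in THF, 0 °C to rt.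
- The acidic salicylaldehyde hydroxyl suits this activation mode, and step 8 becomes unnecessary.
- The route is rejoined at 13, and no compound outside the list is made (F0).

## Further compounds

F1 | step 12 | methyl 3-[3,5-bis(benzyloxy)-2-(Ar'CH2)phenoxy]-2-hydroxy-3-(4-methoxyphenyl)propanoate (racemic, one enantiomer drawn) | COc1ccc(cc1)[C@@H](Oc1cc(OCc2ccccc2)cc(OCc2ccccc2)c1Cc1c(OCc2ccccc2)c(C(=O)CCc2ccc(OCc3ccccc3)cc2)c(OCc2ccccc2)c(C)c1OC)[C@H](C(=O)OC)O
F2 | step 12 | 3-[3,5-bis(benzyloxy)-2-(Ar'CH2)phenoxy]-2-hydroxy-3-(4-methoxyphenyl)propanoic acid (racemic, one enantiomer drawn) | COc1ccc(cc1)[C@@H](Oc1cc(OCc2ccccc2)cc(OCc2ccccc2)c1Cc1c(OCc2ccccc2)c(C(=O)CCc2ccc(OCc3ccccc3)cc2)c(OCc2ccccc2)c(C)c1OC)[C@H](C(=O)O)O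
F3 | step 12 | 3-O-trifluoroacetate of ketol 17 (racemic, trans isomer drawn) | COc1ccc(cc1)[C@@H]1[C@H](C(=O)c2c(OCc3ccccc3)cc(OCc3ccccc3)c(Cc3c(OCc4ccccc4)c(C(=O)CCc4ccc(OCc5ccccc5)cc4)c(OCc4ccccc4)c(C)c3OC)c2O1)OC(=O)C(F)(F)F
F4 | step 6 | 3,5-bis(benzyloxy)phenyl diethylcarbamate | CCN(CC)C(=O)Oc1cc(OCc2ccccc2)cc(OCc2ccccc2)c1
F5 | step 6 | ring A' benzylic bromide Ar'CH2Br | Cc1c(OC)c(CBr)c(OCc2ccccc2)c(C(=O)CCc2ccc(OCc3ccccc3)cc2)c1OCc1ccccc1
F6 | step 6 | [2,4-bis(benzyloxy)-6-(diethylcarbamoyloxy)phenyl]zinc chloride | CCN(CC)C(=O)Oc1cc(OCc2ccccc2)cc(OCc2ccccc2)c1[Zn]Cl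
F7 | step 6 | 3,5-bis(benzyloxy)-2-(Ar'CH2)phenyl diethylcarbamate | CCN(CC)C(=O)Oc1cc(OCc2ccccc2)cc(OCc2ccccc2)c1Cc1c(OCc2ccccc2)c(C(=O)CCc2ccc(OCc3ccccc3)cc2)c(OCc2ccccc2)c(C)c1OC
F0 | step 9 | none | none
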